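The numbers of this flask are assumed, and the outcome is calculated.

The initiator here can begin a chain or fall to spent initiator A, its way to spent initiator B being far slower than the way to spent initiator A, and the count of chains rests on how that split runs while free monomer is being fed in.

free monomer 0.80 M (fed, over 2.5 d); initiator 40 mM; time 2.5 d; the fed solution adds 0.50 times the starting volume

    free monomer + initiator → living end + monomer in chains (k1 = 0.0015 L mol⁻¹ min⁻¹)
    free monomer + living end → monomer in chains + living end, rate k2*[living end]*[free monomer] (k2 = 0.018 L mol⁻¹ min⁻¹)
    free monomer → uncatalysed product (k3 = 4.6 × 10⁻⁵ min⁻¹)
    initiator → spent initiator B (k4 = 3.3 × 10⁻⁷ min⁻¹)
    initiator → spent initiator A (k5 = 5.7 × 10⁻⁴ min⁻¹)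

* average number of monomer units in a chain (chains begun, living or dead) at 2.5 d
* part of the free monomer that has reacted at 2.5 d

- every charge counts on the volume at the start, and the solution that is fed holds the whole dose
- the average divides the monomer in chains by the number of chains begun, living and dead together
- run time (flask): 2.5 d

I set this flask beside its neighbour with 0.10 M of initiator, which has the same feed and the same constants. Each initiator molecule chooses between the two ways in proportion to their rates, and these balance at a break-even free monomer:

[free monomer]ₑ = 0.380 M

At the start, [free monomer] is zero, so the share beginning chains is zero. At the initiator's lifetime on the way to spent initiator A, 1.22 d, the feed has put in, ignoring uptake: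

[free monomer] = 0.313 M

That is less than break-even, and the share there is 45.2 %. I join the two ends: initiator lost before that time goes at the mean of the two shares, and the rest at the later share. This gives the chain share, the part of the charged initiator that begins a chain (the initiator efficiency):

share = 30.9 %

The initiator charge does not enter this reckoning, so I give both flasks this share. For this flask I then reckon 0.0124 M of chains per starting volume. For the neighbour I reckon more in proportion to its larger charge, so I expect it to take up free monomer faster on the same feed. My hand reckoning stops at this count.

The forecast gives 13 units per chain (12 to 14.2) and 25.6 % reacted (23.5 % to 28 %), “from a rough coarse-step run through the feed rather than an exact solution”. It counts about 0.011 M of chains where I count 0.0124 M.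

The flask gives 13.1 units per chain and 25.6 % reacted, both inside the forecast's ranges. At 2.50 d, 3.3 % of the initiator's charge remains in this flask, against 74 % of the free monomer's. This flask's living end of 0.00760 M, multiplied by the final volume over the starting volume, reads as a chain share so far of 28.5 %, against my 30.9 %.

For the neighbour, the share gives 0.0309 M of chains per starting volume, so 0.0206 M of living end at the end. That flask gives 0.0178 M of living end, 11.2 units per chain and 43.3 % reacted.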